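**Strategy.** The cyclohexane ring is numbered C1 (ketone), C2 (methyl-bearing epoxide carbon), C3 (epoxide CH), C4 (CH2), C5 (side-chain carbon) and C6 (angeloyloxy carbon). It is cut into two enals: prenal supplies C1–C2(Me)–C3 and a 2-substituted acrolein supplies C4–C5–C6. One proline-catalysed formal [3+3] annulation joins them, forming C3–C4 by vinylogous Michael addition and C1–C6 by aldol condensation. The step exploits the fact that the four contiguous oxygenated ring carbons (C3, C2, C1, C6) are exactly the sp2 carbons of the resulting cross-conjugated dienal. The formyl group left on C1 is an activating group, later excised oxidatively to unveil the ketone.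

Key step: step 3

Assumption: the sense of induction of proline in step 3 cannot be predicted with certainty; the catalyst enantiomer is chosen to deliver the (S)-dienal 7. Compounds 1, 4 and 11 are taken as commercial.

Step 1
Reactants: 1 methyl 4,4-dimethoxybutanoate
Product: 2 4,4-dimethoxybutanal
Conditions: i-Bu2AlH (1.05 equiv), CH2Cl2, −78 °C; aq. potassium sodium tartrate (KNaC4H4O6)
Reagents that add atoms: none
Why: Partial reduction of an ester with i-Bu2AlH at −78 °C stops at the aldehyde through the stable tetrahedral aluminium hemiacetal; the acetal is inert.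

Step 2
Reactants: 2 4,4-dimethoxybutanal
Product: 3 4,4-dimethoxy-2-methylidenebutanal
Conditions: 37% aq. CH2O, pyrrolidine (10 mol %), propionic acid (10 mol %), i-PrOH, 45 °C
Reagents that add atoms: formaldehyde, C=O
Why: Amine-catalysed α-methylenation of an aldehyde (Mannich condensation with formaldehyde, then elimination of the amine) gives the 2-substituted acrolein; no stereocentre is formed.

Step 3
Reactants: 3 4,4-dimethoxy-2-methylidenebutanal, 4 3-methylbut-2-enal (prenal)
Product: 7 (3S)-3-(2,2-dimethoxyethyl)-6-methylcyclohexa-1,5-diene-1-carbaldehyde, via dialdehyde Michael adduct 5 (not isolated), via hydroxy aldehyde 6 (not isolated)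
Conditions: proline (30 mol %, using the enantiomer that gives the (S)-dienal), 4 (1.5 equiv), DMF, −10 °C to rt
Reagents that add atoms: none
Why: Proline condenses with prenal to a dienamine whose terminal γ-carbon adds to the β-methylene of enal 3 (vinylogous Michael addition, C3–C4) to give 5; renewed dienamine formation towards C3 lets the α-carbon attack the tethered aldehyde in a 6-(enolexo)-exo-trig aldol closure (C1–C6) to give 6, and loss of water gives the cross-conjugated dienal 7. This is the amine-catalysed formal [3+3] annulation of two enals (Michael addition/aldol condensation), a known reaction type. Only C5 survives as a stereocentre: it is epimerisable α to the aldehyde in 5 and is fixed in the proline-bound, carboxylic-acid-organised chair-like aldol transition state, which places the dimethoxyethyl group equatorial and so passes one C5 epimer on to ring closure (dynamic kinetic resolution). The step needs γ- over α-attack in the Michael event and closure through the donor α-carbon, not the acceptor α-carbon; the first follows from the unhindered terminal CH2 of the dienamine, the second from the α-branch of 3, whose enamine carbon would have to become quaternary and could not then eliminate the amine. Prenal, a β,β-disubstituted enal, is a poor acceptor, and 3 has no conjugated γ-hydrogen and cannot act as donor, so the cross-reaction should prevail over self-condensation.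

Step 4
Reactants: 7 (3S)-3-(2,2-dimethoxyethyl)-6-methylcyclohexa-1,5-diene-1-carbaldehyde
Product: 8 (1R,5S,6S)-5-(2,2-dimethoxyethyl)-2-methyl-7-oxabicyclo[4.1.0]hept-2-ene-1-carbaldehyde (epoxide oxygen trans to the side chain)
Conditions: 30% aq. H2O2, NaOH (0.2 equiv), MeOH, 0 °C
Reagents that add atoms: hydrogen peroxide, OO
Why: Weitz–Scheffer nucleophilic epoxidation: hydroperoxide adds only to C6, the β-carbon of the enal (C2=C3 is cross-conjugated and not an acceptor), anti to the adjacent C5 substituent, which sets C6–O trans to the side chain and C1 with it.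

Step 5
Reactants: 8 (1R,5S,6S)-5-(2,2-dimethoxyethyl)-2-methyl-7-oxabicyclo[4.1.0]hept-2-ene-1-carbaldehyde
Product: 10 (5S,6S)-5-(2,2-dimethoxyethyl)-6-hydroxy-2-methylcyclohex-2-en-1-one, via epoxy formate 9 (not isolated)
Conditions: mCPBA (1.1 equiv), NaHCO3, CH2Cl2, 0 °C; then K2CO3 (0.1 equiv), MeOH, 0 °C
Reagents that add atoms: mCPBA, OOC(=O)c1cccc(Cl)c1
Why: Baeyer–Villiger (Dakin-type) oxidation: the tertiary, oxygen-bearing C1 migrates in preference to hydrogen to give formate 9; methanolysis frees the C1 alkoxide, which expels the epoxide oxygen onto C6 with retention and leaves the conjugated C1 ketone.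

Step 6
Reactants: 10 (5S,6S)-5-(2,2-dimethoxyethyl)-6-hydroxy-2-methylcyclohex-2-en-1-one, 11 angelic acid
Product: 13 (1S,6S)-6-(2,2-dimethoxyethyl)-3-methyl-2-oxocyclohex-3-en-1-yl (Z)-2-methylbut-2-enoate, via mixed anhydride 12 (not isolated)
Conditions: 11, 2,4,6-trichlorobenzoyl chloride, Et3N, toluene, rt; then 10, 75 °C (no DMAP)
Reagents that add atoms: none
Why: Yamaguchi esterification through mixed anhydride 12 without DMAP, the conditions under which hindered secondary alcohols are acylated with angelic acid without Z-to-E isomerisation; no stereocentre is touched.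

Step 7
Reactants: 13 (1S,6S)-6-(2,2-dimethoxyethyl)-3-methyl-2-oxocyclohex-3-en-1-yl (Z)-2-methylbut-2-enoate
Product: 14 (1S,2S,6S)-6-(2,2-dimethoxyethyl)-2-hydroxy-3-methylcyclohex-3-en-1-yl (Z)-2-methylbut-2-enoate
Conditions: NaBH4, CeCl3·7H2O, MeOH, −78 °C
Reagents that add atoms: none
Why: Luche 1,2-reduction: axial hydride delivery to the half-chair enone, whose C5 and C6 substituents are pseudo-equatorial, should give the pseudo-equatorial C1 alcohol, trans to the C6 ester and cis to the C5 side chain (as carvone gives cis-carveol); ester and acetal are inert.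

Step 8
Reactants: 14 (1S,2S,6S)-6-(2,2-dimethoxyethyl)-2-hydroxy-3-methylcyclohex-3-en-1-yl (Z)-2-methylbut-2-enoate
Product: 15 (1R,2R,3S,4S,6S)-4-(2,2-dimethoxyethyl)-2-hydroxy-1-methyl-7-oxabicyclo[4.1.0]heptan-3-yl (Z)-2-methylbut-2-enoate
Conditions: VO(acac)2 (5 mol %), t-BuOOH (decane solution), CH2Cl2, 0 °C to rt
Reagents that add atoms: tert-butyl hydroperoxide, CC(C)(C)OO
Why: Hydroxyl-directed epoxidation of the allylic alcohol delivers oxygen to the face of the C1 hydroxyl, which sets C2 and C3 with the epoxide cis to the C5 side chain and trans to the C6 ester; the electron-poor angelate alkene does not react.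

Step 9
Reactants: 15 (1R,2R,3S,4S,6S)-4-(2,2-dimethoxyethyl)-2-hydroxy-1-methyl-7-oxabicyclo[4.1.0]heptan-3-yl (Z)-2-methylbut-2-enoate
Product: 16 (1S,3S,4S,6S)-4-(2,2-dimethoxyethyl)-1-methyl-2-oxo-7-oxabicyclo[4.1.0]heptan-3-yl (Z)-2-methylbut-2-enoate
Conditions: Dess–Martin periodinane, NaHCO3, CH2Cl2, 0 °C to rt
Reagents that add atoms: none
Why: Dess–Martin oxidation of the secondary alcohol to the ketone under buffered, non-epimerising conditions; epoxide and esters are inert.

Step 10
Reactants: 16 (1S,3S,4S,6S)-4-(2,2-dimethoxyethyl)-1-methyl-2-oxo-7-oxabicyclo[4.1.0]heptan-3-yl (Z)-2-methylbut-2-enoate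
Product: 17 (1S,3S,4S,6S)-1-methyl-2-oxo-4-(2-oxoethyl)-7-oxabicyclo[4.1.0]heptan-3-yl (Z)-2-methylbut-2-enoate
Conditions: pyridinium p-toluenesulfonate (cat.), acetone–H2O (10:1), 40 °C
Reagents that add atoms: water, O
Why: Acid-catalysed hydrolysis of the dimethyl acetal; the α,β-epoxy ketone is deactivated towards acid opening by the adjacent carbonyl.

Step 11
Reactants: 17 (1S,3S,4S,6S)-1-methyl-2-oxo-4-(2-oxoethyl)-7-oxabicyclo[4.1.0]heptan-3-yl (Z)-2-methylbut-2-enoate
Product: 18 (1S,3S,4S,6S)-1-methyl-2-oxo-4-(3-oxoprop-1-en-2-yl)-7-oxabicyclo[4.1.0]heptan-3-yl (Z)-2-methylbut-2-enoate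
Conditions: 37% aq. CH2O, pyrrolidine (10 mol %), propionic acid (10 mol %), i-PrOH, 45 °C
Reagents that add atoms: formaldehyde, C=O
Why: Amine-catalysed α-methylenation (Mannich condensation–elimination) of the aldehyde, which enolises far more readily than the hindered ketone, installs the exocyclic methylene carbon of the side chain.

Step 12
Reactants: 18 (1S,3S,4S,6S)-1-methyl-2-oxo-4-(3-oxoprop-1-en-2-yl)-7-oxabicyclo[4.1.0]heptan-3-yl (Z)-2-methylbut-2-enoate
Product: 19 (1S,3S,4S,6S)-4-[(3S)-3-hydroxyhexa-1,5-dien-2-yl]-1-methyl-2-oxo-7-oxabicyclo[4.1.0]heptan-3-yl (Z)-2-methylbut-2-enoate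
Conditions: (S)-BINOL (20 mol %), Ti(OiPr)4 (10 mol %), 4 Å molecular sieves, CH2Cl2, rt; then 18, allylSnBu3 (1.5 equiv), −20 °C
Reagents that add atoms: allyltributylstannane, C=CC[Sn](CCCC)(CCCC)CCCC
Why: Keck asymmetric allylation: the titanium–(S)-BINOL complex directs the allyl group to the Si face of the aldehyde, which sets the side-chain carbinol centre as S under catalyst control; under these conditions the stannane adds to aldehydes and not to ketones.

Step 13
Reactants: 19 (1S,3S,4S,6S)-4-[(3S)-3-hydroxyhexa-1,5-dien-2-yl]-1-methyl-2-oxo-7-oxabicyclo[4.1.0]heptan-3-yl (Z)-2-methylbut-2-enoate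
Product: 20 (1S,3S,4S,6S)-4-[(3S)-3-acetoxyhexa-1,5-dien-2-yl]-1-methyl-2-oxo-7-oxabicyclo[4.1.0]heptan-3-yl (Z)-2-methylbut-2-enoate
Conditions: Ac2O, pyridine, CH2Cl2, 0 °C to rt (no DMAP)
Reagents that add atoms: acetic anhydride, CC(=O)OC(C)=O
Why: Acetylation (nucleophilic acyl substitution) of the only free hydroxyl, run without DMAP to spare the angelate geometry.

Step 14
Reactants: 20 (1S,3S,4S,6S)-4-[(3S)-3-acetoxyhexa-1,5-dien-2-yl]-1-methyl-2-oxo-7-oxabicyclo[4.1.0]heptan-3-yl (Z)-2-methylbut-2-enoate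
Product: 21 (1S,3S,4S,6S)-4-[(3S)-3-acetoxy-6-methylhepta-1,5-dien-2-yl]-1-methyl-2-oxo-7-oxabicyclo[4.1.0]heptan-3-yl (Z)-2-methylbut-2-enoate (CNP0125636.1)
Conditions: second-generation Grubbs catalyst RuCl2(=CHPh)(PCy3)(H2IMes) (5 mol %), 2-methylbut-2-ene (excess), CH2Cl2, 35 °C
Reagents that add atoms: 2-methylbut-2-ene, CC=C(C)C
Why: Olefin cross-metathesis of the monosubstituted alkene with excess 2-methylbut-2-ene installs the isopropylidene terminus; the 1,1-disubstituted side-chain alkene and the trisubstituted, electron-poor angelate alkene should stay out of the catalytic cycle, and no stereocentre is touched.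

**Compound list**

1 | methyl 4,4-dimethoxybutanoate | COC(=O)CCC(OC)OC | starting material
2 | 4,4-dimethoxybutanal | O=CCCC(OC)OC | intermediate
3 | 4,4-dimethoxy-2-methylidenebutanal | C=C(C=O)CC(OC)OC | intermediate
4 | 3-methylbut-2-enal (prenal) | CC(C)=CC=O | starting material
5 | 2-(2,2-dimethoxyethyl)-5-methylhept-5-enedial (Michael adduct; C2 labile, alkene geometry open) | COC(OC)CC(C=O)CCC(C)=CC=O | intermediate
6 | (3S)-3-(2,2-dimethoxyethyl)-2-hydroxy-6-methylcyclohex-5-ene-1-carbaldehyde (aldol adduct; mixture at C1 and C2) | COC(OC)C[C@@H]1CC=C(C)C(C=O)C1O | intermediate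
7 | (3S)-3-(2,2-dimethoxyethyl)-6-methylcyclohexa-1,5-diene-1-carbaldehyde | COC(OC)C[C@@H]1CC=C(C)C(C=O)=C1 | intermediate
8 | (1R,5S,6S)-5-(2,2-dimethoxyethyl)-2-methyl-7-oxabicyclo[4.1.0]hept-2-ene-1-carbaldehyde | COC(OC)C[C@@H]1CC=C(C)[C@@]2(C=O)O[C@@H]12 | intermediate
9 | (1S,5S,6S)-5-(2,2-dimethoxyethyl)-2-methyl-7-oxabicyclo[4.1.0]hept-2-en-1-yl formate | COC(OC)C[C@@H]1CC=C(C)[C@@]2(OC=O)O[C@@H]12 | intermediate
10 | (5S,6S)-5-(2,2-dimethoxyethyl)-6-hydroxy-2-methylcyclohex-2-en-1-one (hydroxyl trans to the side chain) | COC(OC)C[C@@H]1CC=C(C)C(=O)[C@H]1O | intermediate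
11 | angelic acid, (Z)-2-methylbut-2-enoic acid | C/C=C(/C)C(=O)O | starting material
12 | (Z)-2-methylbut-2-enoic 2,4,6-trichlorobenzoic anhydride | C/C=C(/C)C(=O)OC(=O)c1c(Cl)cc(Cl)cc1Cl | intermediate
13 | (1S,6S)-6-(2,2-dimethoxyethyl)-3-methyl-2-oxocyclohex-3-en-1-yl (Z)-2-methylbut-2-enoate | COC(OC)C[C@@H]1CC=C(C)C(=O)[C@H]1OC(=O)/C(C)=C\C | intermediate
14 | (1S,2S,6S)-6-(2,2-dimethoxyethyl)-2-hydroxy-3-methylcyclohex-3-en-1-yl (Z)-2-methylbut-2-enoate | COC(OC)C[C@@H]1CC=C(C)[C@H](O)[C@H]1OC(=O)/C(C)=C\C | intermediate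
15 | (1R,2R,3S,4S,6S)-4-(2,2-dimethoxyethyl)-2-hydroxy-1-methyl-7-oxabicyclo[4.1.0]heptan-3-yl (Z)-2-methylbut-2-enoate | COC(OC)C[C@@H]1C[C@@H]2O[C@]2(C)[C@H](O)[C@H]1OC(=O)/C(C)=C\C | intermediate
16 | (1S,3S,4S,6S)-4-(2,2-dimethoxyethyl)-1-methyl-2-oxo-7-oxabicyclo[4.1.0]heptan-3-yl (Z)-2-methylbut-2-enoate | COC(OC)C[C@@H]1C[C@@H]2O[C@]2(C)C(=O)[C@H]1OC(=O)/C(C)=C\C | intermediate
17 | (1S,3S,4S,6S)-1-methyl-2-oxo-4-(2-oxoethyl)-7-oxabicyclo[4.1.0]heptan-3-yl (Z)-2-methylbut-2-enoate | O=CC[C@@H]1C[C@@H]2O[C@]2(C)C(=O)[C@H]1OC(=O)/C(C)=C\C | intermediate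
18 | (1S,3S,4S,6S)-1-methyl-2-oxo-4-(3-oxoprop-1-en-2-yl)-7-oxabicyclo[4.1.0]heptan-3-yl (Z)-2-methylbut-2-enoate | C=C(C=O)[C@@H]1C[C@@H]2O[C@]2(C)C(=O)[C@H]1OC(=O)/C(C)=C\C | intermediate
19 | (1S,3S,4S,6S)-4-[(3S)-3-hydroxyhexa-1,5-dien-2-yl]-1-methyl-2-oxo-7-oxabicyclo[4.1.0]heptan-3-yl (Z)-2-methylbut-2-enoate | C=C([C@H](CC=C)O)[C@@H]1C[C@@H]2O[C@]2(C)C(=O)[C@H]1OC(=O)/C(C)=C\C | intermediate
20 | (1S,3S,4S,6S)-4-[(3S)-3-acetoxyhexa-1,5-dien-2-yl]-1-methyl-2-oxo-7-oxabicyclo[4.1.0]heptan-3-yl (Z)-2-methylbut-2-enoate | C=C([C@H](CC=C)OC(C)=O)[C@@H]1C[C@@H]2O[C@]2(C)C(=O)[C@H]1OC(=O)/C(C)=C\C | intermediate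
21 | (1S,3S,4S,6S)-4-[(3S)-3-acetoxy-6-methylhepta-1,5-dien-2-yl]-1-methyl-2-oxo-7-oxabicyclo[4.1.0]heptan-3-yl (Z)-2-methylbut-2-enoate | C=C([C@H](CC=C(C)C)OC(C)=O)[C@@H]1C[C@@H]2O[C@]2(C)C(=O)[C@H]1OC(=O)/C(C)=C\C | target

**Step count.** Total: 14 steps. Longest linear sequence: 14 steps (1 to 21).

**Steps most likely to fail**

Step 3. What may go wrong is weak facial control in the ring-closing aldol, or erosion of the C5 configuration by reversible dienamine formation on the product (its C5–H is vinylogously acidic). The fallback gives up catalyst control in favour of an enzymatic resolution. It sets out from 3 and 4: the same annulation is run with pyrrolidinium acetate to give racemic dienal F1, which is taken through the operations of steps 4 and 5 to racemic trans-epoxy aldehyde F2 and racemic trans-hydroxy enone F3. Lipase-catalysed acetylation (Burkholderia cepacia lipase, vinyl acetate, t-BuOMe) should then acylate, by Kazlauskas' rule with the C5 side as the large group, the (5S,6S)-enantiomer to the (5S,6S)-acetate F4. F4 is separated from the unreacted antipode and methanolysed (K2CO3, MeOH, 0 °C), and the route is rejoined at 10.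

Step 5. What may go wrong is peracid epoxidation of the C2=C3 alkene competing with acyl migration, or acid-induced opening of the vinyl epoxide before the Baeyer–Villiger step. The fallback changes the order of events and sets out from 7, bypassing 8. Seleninic-acid-catalysed Baeyer–Villiger oxidation of the enal (30% H2O2, PhSeO2H cat., CH2Cl2) gives the dienyl formate F5. Methanolysis (K2CO3, MeOH) gives the carvone-type (5S)-enone F6. Its kinetic lithium enolate (LiN(SiMe3)2, THF, −78 °C) is hydroxylated with 2-(phenylsulfonyl)-3-phenyloxaziridine anti to the C5 substituent, and the route is rejoined at 10.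

Step 7. What may go wrong is hydride delivery from the face anti to the C6 oxygen, or a 1,2-shift of the angeloyl group onto the new alkoxide. The fallback corrects the configuration by inversion rather than by another reduction and sets out from 13. If the C1-epimeric alcohol F7 predominates, a Mitsunobu reaction (PPh3, DIAD, HCO2H, THF, 0 °C) gives the inverted formate F8. Selective cleavage of the formate (KHCO3, MeOH, 0 °C) leaves the angelate in place, and the route is rejoined at 14.

**Further compounds**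

F1 | step 3 | racemic 3-(2,2-dimethoxyethyl)-6-methylcyclohexa-1,5-diene-1-carbaldehyde | COC(OC)CC1CC=C(C)C(C=O)=C1
F2 | step 3 | racemic trans-5-(2,2-dimethoxyethyl)-2-methyl-7-oxabicyclo[4.1.0]hept-2-ene-1-carbaldehyde (relative configuration as in 8) | COC(OC)CC1CC=C(C)C2(C=O)OC12
F3 | step 3 | racemic trans-5-(2,2-dimethoxyethyl)-6-hydroxy-2-methylcyclohex-2-en-1-one (relative configuration as in 10) | COC(OC)CC1CC=C(C)C(=O)C1O
F4 | step 3 | (1S,6S)-6-(2,2-dimethoxyethyl)-3-methyl-2-oxocyclohex-3-en-1-yl acetate | COC(OC)C[C@@H]1CC=C(C)C(=O)[C@H]1OC(C)=O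
F5 | step 5 | (3S)-3-(2,2-dimethoxyethyl)-6-methylcyclohexa-1,5-dien-1-yl formate | COC(OC)C[C@@H]1CC=C(C)C(OC=O)=C1
F6 | step 5 | (5S)-5-(2,2-dimethoxyethyl)-2-methylcyclohex-2-en-1-one | COC(OC)C[C@@H]1CC=C(C)C(=O)C1
F7 | step 7 | (1S,2R,6S)-6-(2,2-dimethoxyethyl)-2-hydroxy-3-methylcyclohex-3-en-1-yl (Z)-2-methylbut-2-enoate (C1 epimer of 14 in the ring numbering of the overview) | COC(OC)C[C@@H]1CC=C(C)[C@@H](O)[C@H]1OC(=O)/C(C)=C\C
F8 | step 7 | (1S,2S,6S)-6-(2,2-dimethoxyethyl)-2-(formyloxy)-3-methylcyclohex-3-en-1-yl (Z)-2-methylbut-2-enoate | COC(OC)C[C@@H]1CC=C(C)[C@H](OC=O)[C@H]1OC(=O)/C(C)=C\C
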